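**Strategy.** The 36-membered lactone ring is opened at C2–C3. Because C2 lies α to the lactone carbonyl C1 and C3 carries only methyl, hydrogen and the C4 chain, the ring can be closed by an intramolecular Horner–Wadsworth–Emmons olefination: a phosphonoacetate on the C35 oxygen (C1–C2) attacks a C3 aldehyde and forms the macrocyclic (E)-C2=C3 enoate in one operation. The precursor is a fully protected linear C3–C40 chain with eleven stereocentres, assembled from a C3–C25 aldehyde (iterative silyl dithiane/epichlorohydrin anion relay) and a C26–C40 methyl ketone. The C3 methyl is then added by catalytic asymmetric conjugate addition.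

Key step: step 28

Remark: atoms are numbered as in the macrolide (C1 lactone carbonyl, ring oxygen on C35, side chain C36–C40). "Configured as in 55" means the same spatial arrangement as at that carbon of the target. Compound 1 is taken as purchasable. The reagent solution 5 of step 3 is made as a fresh batch directly before each of steps 4 to 8.

Step 1
Reactants: 1 tert-butyl(but-3-en-1-yloxy)dimethylsilane
Product: 2 rac-tert-butyldimethyl[2-(oxiran-2-yl)ethoxy]silane
Conditions: mCPBA, NaHCO3, CH2Cl2, 0 °C → rt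
Reagents that add atoms: mCPBA (3-chloroperoxybenzoic acid), OOC(=O)c1cccc(Cl)c1
Why: Prilezhaev epoxidation of the unhindered terminal alkene, the silyl ether being inert; the product is racemic by design.

Step 2
Reactants: 2 rac-tert-butyldimethyl[2-(oxiran-2-yl)ethoxy]silane
Product: 3 (S)-tert-butyldimethyl[2-(oxiran-2-yl)ethoxy]silane
Conditions: (S,S)-(salen)Co(OAc) [cobalt acetate complex of (S,S)-N,N'-bis(3,5-di-tert-butylsalicylidene)cyclohexane-1,2-diamine, 0.5 mol%], H2O (0.55 equiv), THF, 0 °C → rt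
Reagents that add atoms: none
Why: Jacobsen hydrolytic kinetic resolution, in which the (S,S)-cobalt complex should hydrolyse the (R)-epoxide much faster and leave (S)-3, whose stereocentre becomes C5.

Step 3
Reactants: 4 2-(tert-butyldimethylsilyl)-1,3-dithiane
Product: 5 2-lithio-2-(tert-butyldimethylsilyl)-1,3-dithiane (Et2O solution, used at once)
Conditions: t-BuLi, Et2O, −78 → −45 °C
Reagents that add atoms: tert-butyllithium, [Li]C(C)(C)C
Why: Corey–Seebach-type metalation, tert-butyllithium removing the dithiane C2 proton that two sulfur atoms and silicon acidify.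

Step 4
Reactants: 3 (S)-tert-butyldimethyl[2-(oxiran-2-yl)ethoxy]silane, 5 2-lithio-2-(tert-butyldimethylsilyl)-1,3-dithiane, 6 (S)-epichlorohydrin
Product: 9 C3–C10 epoxide, via C5 lithium alkoxide 7 (not isolated), via C9 chlorohydrin alkoxide 8 (not isolated)
Conditions: 5 in Et2O, 3, −78 → −25 °C; then 6, HMPA, THF, −78 °C → rt
Reagents that add atoms: none
Why: Anion relay (silyl dithiane linchpin) coupling: 5 opens 3 at its CH2 (C6), HMPA triggers the 1,4-Brook rearrangement that silylates O5 and regenerates the C7 carbanion, which opens 6 at the epoxide CH2 (C8) before the chloro alkoxide closes to the C9–C10 epoxide; C5 and C9 are carried over from 3 and 6 because no bond at either stereocentre is broken.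

Step 5
Reactants: 9 C3–C10 epoxide, 5 2-lithio-2-(tert-butyldimethylsilyl)-1,3-dithiane, 10 (R)-epichlorohydrin
Product: 13 C3–C14 epoxide, via C9 lithium alkoxide 11 (not isolated), via C13 chlorohydrin alkoxide 12 (not isolated)
Conditions: 5 in Et2O, 9, −78 → −25 °C; then 10, HMPA, THF, −78 °C → rt
Reagents that add atoms: none
Why: Second anion relay cycle (epoxide opening, 1,4-Brook rearrangement, alkylation, epoxide closure), which installs the C11 dithiane and the C9 silyl ether and takes C13 unchanged from (R)-epichlorohydrin.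

Step 6
Reactants: 13 C3–C14 epoxide, 5 2-lithio-2-(tert-butyldimethylsilyl)-1,3-dithiane, 6 (S)-epichlorohydrin
Product: 16 C3–C18 epoxide, via C13 lithium alkoxide 14 (not isolated), via C17 chlorohydrin alkoxide 15 (not isolated)
Conditions: 5 in Et2O, 13, −78 → −25 °C; then 6, HMPA, THF, −78 °C → rt
Reagents that add atoms: none
Why: Third anion relay cycle, which installs the C15 dithiane and the C13 silyl ether and takes C17 unchanged from (S)-epichlorohydrin.

Step 7
Reactants: 16 C3–C18 epoxide, 5 2-lithio-2-(tert-butyldimethylsilyl)-1,3-dithiane, 10 (R)-epichlorohydrin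
Product: 19 C3–C22 epoxide, via C17 lithium alkoxide 17 (not isolated), via C21 chlorohydrin alkoxide 18 (not isolated)
Conditions: 5 in Et2O, 16, −78 → −25 °C; then 10, HMPA, THF, −78 °C → rt
Reagents that add atoms: none
Why: Fourth anion relay cycle, which installs the C19 dithiane and the C17 silyl ether and takes C21 unchanged from (R)-epichlorohydrin.

Step 8
Reactants: 19 C3–C22 epoxide, 5 2-lithio-2-(tert-butyldimethylsilyl)-1,3-dithiane, 20 ethylene oxide
Product: 22 C3–C25 pentakis-dithiane primary alcohol, via C21 lithium alkoxide 21 (not isolated)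
Conditions: 5 in Et2O, 19, −78 → −25 °C; then 20, HMPA, THF, −78 °C → rt; aq. NH4Cl
Reagents that add atoms: none
Why: Fifth anion relay cycle terminated by ethylene oxide, which installs the C23 dithiane and the C21 silyl ether, adds C24–C25 as a free primary alcohol and creates no stereocentre.

Step 9
Reactants: 22 C3–C25 pentakis-dithiane primary alcohol
Product: 23 C3–C25 primary alcohol
Conditions: Raney Ni (W-2), EtOH, reflux
Reagents that add atoms: none
Why: Mozingo desulfurisation hydrogenolyses the five dithianes to the C7, C11, C15, C19 and C23 methylene groups, silyl ethers and the alcohol being inert and no alkene being present at this stage.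

Step 10
Reactants: 23 C3–C25 primary alcohol
Product: 24 C3–C25 aldehyde (left fragment)
Conditions: Dess–Martin periodinane, NaHCO3, CH2Cl2, 0 °C → rt
Reagents that add atoms: none
Why: Dess–Martin oxidation of the only free (primary) alcohol to the C25 aldehyde under buffered conditions that spare silyl ethers.

Step 11
Reactants: 25 (E)-hept-2-en-1-ol
Product: 26 (2R,3R)-2,3-epoxyheptan-1-ol
Conditions: Ti(OiPr)4 (10 mol%), D-(−)-diethyl tartrate (12 mol%), t-BuOOH, 4 Å MS, CH2Cl2, −20 °C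
Reagents that add atoms: tert-butyl hydroperoxide, CC(C)(C)OO
Why: Sharpless asymmetric epoxidation, in which the D-(−)-tartrate titanium complex delivers oxygen to the face of the (E)-allylic alcohol that gives the (2R,3R)-epoxide and thereby fixes C35.

Step 12
Reactants: 26 (2R,3R)-2,3-epoxyheptan-1-ol
Product: 27 (2S,3S)-3-methylheptane-1,2-diol
Conditions: AlMe3 (3 equiv), hexane/CH2Cl2, 0 °C → rt; aq. Rochelle salt (potassium sodium tartrate)
Reagents that add atoms: trimethylaluminium, C[Al](C)C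
Why: Aluminium-alkoxide-directed SN2 opening of the 2,3-epoxy alcohol at C3 with inversion, which places the C36 methyl anti to the C35 hydroxyl.

Step 13
Reactants: 27 (2S,3S)-3-methylheptane-1,2-diol
Product: 29 (2S)-2-[(2S)-hexan-2-yl]oxirane, via primary tosylate 28 (not isolated)
Conditions: NaH, N-tosylimidazole, THF, 0 °C → rt
Reagents that add atoms: none
Why: One-pot selective primary sulfonylation and Williamson-type ring closure by the secondary alkoxide, which keeps the C35–O bond and hence the configuration.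

Step 14
Reactants: 30 2-(2-bromoethyl)-1,3-dioxane, 6 (S)-epichlorohydrin
Product: 32 (S)-1-chloro-5-(1,3-dioxan-2-yl)pentan-2-ol, via Grignard reagent 31 (not isolated)
Conditions: 30, Mg, THF, rt; then 6, CuI (10 mol%), THF, −40 → −20 °C; aq. NH4Cl
Reagents that add atoms: none
Why: Copper-catalysed Grignard opening of the epoxide CH2 of (S)-epichlorohydrin with the chloride untouched, which takes C29 from the chiral pool.

Step 15
Reactants: 32 (S)-1-chloro-5-(1,3-dioxan-2-yl)pentan-2-ol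
Product: 34 (S)-7-(1,3-dioxan-2-yl)hept-1-en-4-ol, via terminal epoxide 33 (not isolated)
Conditions: NaH, THF, 0 °C → rt; then CH2=CHMgBr, CuI (10 mol%), −30 → 0 °C; aq. NH4Cl
Reagents that add atoms: vinylmagnesium bromide, C=C[Mg]Br
Why: Base closes the chlorohydrin to the epoxide without touching C29, and the copper-catalysed vinyl Grignard opens it at the CH2 (C28) to give the homoallylic alcohol.

Step 16
Reactants: 34 (S)-7-(1,3-dioxan-2-yl)hept-1-en-4-ol
Product: 35 (S)-7-(1,3-dithian-2-yl)hept-1-en-4-ol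
Conditions: HS(CH2)3SH, BF3·OEt2, CH2Cl2, −20 → 0 °C
Reagents that add atoms: propane-1,3-dithiol, SCCCS
Why: Lewis-acid transthioacetalisation, driven by the more stable S,S-acetal, turns C33 into the dithiane needed as an acyl anion equivalent.

Step 17
Reactants: 35 (S)-7-(1,3-dithian-2-yl)hept-1-en-4-ol
Product: 36 (S)-2-{4-[(4-methoxybenzyl)oxy]hept-6-en-1-yl}-1,3-dithiane
Conditions: NaH, PMBCl, Bu4NI (cat.), DMF, 0 °C → rt
Reagents that add atoms: 4-methoxybenzyl chloride, COc1ccc(CCl)cc1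
Why: Williamson etherification of the secondary alkoxide; the PMB ether is the β-alkoxy group that later directs the 1,5-anti aldol.

Step 18
Reactants: 36 (S)-2-{4-[(4-methoxybenzyl)oxy]hept-6-en-1-yl}-1,3-dithiane, 29 (2S)-2-[(2S)-hexan-2-yl]oxirane
Product: 38 C26–C40 hydroxy dithiane, via lithiated dithiane 37 (not isolated)
Conditions: 36, n-BuLi, THF, −25 °C; then 29, −25 → 0 °C; aq. NH4Cl
Reagents that add atoms: none
Why: Corey–Seebach umpolung, the 2-lithio dithiane opening epoxide 29 at its CH2 (C34) so that the C33–C34 bond forms without touching C35 or C36.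

Step 19
Reactants: 38 C26–C40 hydroxy dithiane
Product: 39 C26–C40 β-hydroxy ketone
Conditions: MeI, CaCO3, MeCN/H2O (9:1), 45 °C
Reagents that add atoms: water, O
Why: Alkylative dithiane hydrolysis (S-methylation then hydrolysis) unmasks the C33 ketone under neutral conditions that spare the alkene, the PMB ether and the β-hydroxyl.

Step 20
Reactants: 39 C26–C40 β-hydroxy ketone
Product: 40 C33 alcohol C35 acetate (anti)
Conditions: CH3CHO (5 equiv), SmI2 (0.3 equiv), THF, −10 °C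
Reagents that add atoms: acetaldehyde, CC=O
Why: Evans–Tishchenko reduction, in which the samarium-bound hemiacetal of acetaldehyde delivers hydride intramolecularly through a chair transition state to give the 1,3-anti C33 alcohol and leaves O35 as an acetate whose two carbons become C1 and C2.

Step 21
Reactants: 40 C33 alcohol C35 acetate (anti)
Product: 41 C33 silyl ether
Conditions: TBSOTf, 2,6-lutidine, CH2Cl2, −78 °C
Reagents that add atoms: tert-butyldimethylsilyl triflate, CC(C)(C)[Si](C)(C)OS(=O)(=O)C(F)(F)F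
Why: Silylation of the only free hydroxyl under conditions too mild for acetate migration.

Step 22
Reactants: 41 C33 silyl ether
Product: 42 C26–C40 methyl ketone (right fragment)
Conditions: PdCl2 (10 mol%), CuCl, O2 (1 atm), DMF/H2O (7:1), rt
Reagents that add atoms: water, O
Why: Wacker–Tsuji oxidation of the terminal alkene gives the methyl ketone (Markovnikov) and tolerates acetate, silyl and PMB ethers.

Step 23
Reactants: 42 C26–C40 methyl ketone (right fragment), 24 C3–C25 aldehyde (left fragment)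
Product: 45 C3–C40 syn-C25,C27-diol, via dicyclohexylboron enolate 43 (not isolated), via boron aldolate 44 (not isolated)
Conditions: 42, (c-C6H11)2BCl, Et3N, Et2O, −78 → 0 °C; 24, −78 → −20 °C; LiBH4, −78 °C; then H2O2, pH 7 buffer, MeOH, 0 °C
Reagents that add atoms: none
Why: Boron-mediated aldol of a β-alkoxy methyl ketone, in which the kinetic enolate adds to 24 with 1,5-anti induction from the C29 PMB ether to set C25, and LiBH4 then reduces the six-membered boron aldolate by external hydride attack (Narasaka–Prasad type) to set C27 syn to C25.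

Step 24
Reactants: 45 C3–C40 syn-C25,C27-diol
Product: 46 C25,C27-acetonide
Conditions: Me2C(OMe)2, PPTS (cat.), CH2Cl2, rt
Reagents that add atoms: 2,2-dimethoxypropane, COC(C)(C)OC
Why: Acid-catalysed transacetalisation protects the syn-1,3-diol as its chair acetonide with both substituents equatorial.

Step 25
Reactants: 46 C25,C27-acetonide
Product: 49 C35 diethylphosphonoacetate, via acetate lithium enolate 47 (not isolated), via phosphonite ester 48 (not isolated)
Conditions: LDA (2.2 equiv), THF, −78 °C; ClP(OEt)2, −78 °C → rt; then 30% H2O2, 0 °C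
Reagents that add atoms: diethyl chlorophosphite, CCOP(Cl)OCC; hydrogen peroxide, OO
Why: C-Phosphinylation of the acetate enolate with the chlorophosphite and oxidation of the trivalent phosphorus give the phosphonoacetate without cleaving the hindered C35 ester, the molecule holding no other enolisable site.

Step 26
Reactants: 49 C35 diethylphosphonoacetate
Product: 50 C3 primary alcohol
Conditions: HF·pyridine, pyridine, THF, 0 °C
Reagents that add atoms: none
Why: Selective desilylation, buffered HF·pyridine cleaving the unhindered primary TBS ether much faster than the six secondary ones and leaving acetonide and phosphonate intact.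

Step 27
Reactants: 50 C3 primary alcohol
Product: 51 C3 aldehyde (seco precursor)
Conditions: Dess–Martin periodinane, NaHCO3, CH2Cl2, 0 °C → rt
Reagents that add atoms: none
Why: Dess–Martin oxidation under non-basic conditions, so that the phosphonoacetate does not condense before high dilution is applied.

Step 28
Reactants: 51 C3 aldehyde (seco precursor)
Product: 52 macrocyclic (E)-2-enoate
Conditions: LiCl, i-Pr2NEt, MeCN (1 mM, slow addition of 51), rt
Reagents that add atoms: none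
Why: Lithium chelation acidifies the C35 phosphonoacetate so that the amine generates the phosphonate enolate, whose C2 adds to the C3 aldehyde, and the adduct collapses through the oxaphosphetane to the C2=C3 double bond with loss of lithium diethyl phosphate. The closest known reaction type is the intramolecular Horner–Wadsworth–Emmons macrocyclisation under Masamune–Roush conditions, which is well precedented for large macrolide enoates. It closes the 36-membered lactone ring (O–C1 through C35) by a formally 36-exo-trig addition followed by elimination. No stereocentre is formed, and the (E) geometry should follow from reversible addition and faster collapse of the anti adduct, as usual for stabilised phosphonates. The step needs ring closure to win over oligomerisation, which high dilution and the presence of exactly one aldehyde and one phosphonate secure, while the mild base avoids β-elimination of the C5 silyl ether.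

Step 29
Reactants: 52 macrocyclic (E)-2-enoate
Product: 53 protected 3-methyl macrolactone
Conditions: MeMgBr, CuI (10 mol%), Tol-BINAP (15 mol%, the antipode that delivers methyl to the Re face of C3), t-BuOMe, −20 °C; aq. NH4Cl
Reagents that add atoms: methylmagnesium bromide, C[Mg]Br
Why: Copper-catalysed asymmetric conjugate addition of a Grignard reagent to an (E)-enoate, the chiral copper–bisphosphine complex selecting the Re face of C3 so that C3 becomes (R) under catalyst control while the hindered secondary lactone resists 1,2-addition.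

Step 30
Reactants: 53 protected 3-methyl macrolactone
Product: 54 C29 alcohol
Conditions: DDQ, CH2Cl2/pH 7 buffer (10:1), 0 °C
Reagents that add atoms: none
Why: Oxidative PMB cleavage (benzylic hydride abstraction by DDQ, then hydrolysis), to which silyl ethers, acetonide and the saturated lactone are inert.

Step 31
Reactants: 54 C29 alcohol
Product: 55 target macrolide
Conditions: 48% aq. HF, MeCN, 0 °C → rt
Reagents that add atoms: none
Why: Global acidic deprotection removes the six secondary TBS ethers and the acetonide, under conditions where the lactone and the stereocentres should be stable.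

**Compound list**

1 | tert-butyl(but-3-en-1-yloxy)dimethylsilane | C=CCCO[Si](C)(C)C(C)(C)C | starting material
2 | rac-tert-butyldimethyl[2-(oxiran-2-yl)ethoxy]silane | C1OC1CCO[Si](C)(C)C(C)(C)C | intermediate
3 | (S)-tert-butyldimethyl[2-(oxiran-2-yl)ethoxy]silane (C3–C6, epoxide C5–C6) | C1O[C@H]1CCO[Si](C)(C)C(C)(C)C | intermediate
4 | 2-(tert-butyldimethylsilyl)-1,3-dithiane | CC(C)(C)[Si](C)(C)C1SCCCS1 | starting material
5 | 2-lithio-2-(tert-butyldimethylsilyl)-1,3-dithiane | [Li]C1(SCCCS1)[Si](C)(C)C(C)(C)C | intermediate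
6 | (S)-epichlorohydrin | ClC[C@@H]1CO1 | starting material
7 | lithium alkoxide at C5 of the C3–C7 adduct (2-silyl dithiane at C7) | [Li]O[C@H](CC1(SCCCS1)[Si](C)(C)C(C)(C)C)CCO[Si](C)(C)C(C)(C)C | intermediate
8 | lithium alkoxide of the C9 chlorohydrin (C3–C10; C5 OTBS, C7 dithiane) | [Li]O[C@H](CCl)CC1(SCCCS1)C[C@@H](O[Si](C)(C)C(C)(C)C)CCO[Si](C)(C)C(C)(C)C | intermediate
9 | C3–C10 epoxide (oxirane C9–C10, C7 dithiane, OTBS at C3 and C5; C5, C9 configured as in 55) | C1O[C@H]1CC2(SCCCS2)C[C@@H](O[Si](C)(C)C(C)(C)C)CCO[Si](C)(C)C(C)(C)C | intermediate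
10 | (R)-epichlorohydrin | ClC[C@H]1CO1 | starting material
11 | lithium alkoxide at C9 of the C3–C11 adduct (2-silyl dithiane at C11) | [Li]O[C@H](CC1(SCCCS1)[Si](C)(C)C(C)(C)C)CC2(SCCCS2)C[C@@H](O[Si](C)(C)C(C)(C)C)CCO[Si](C)(C)C(C)(C)C | intermediate
12 | lithium alkoxide of the C13 chlorohydrin (C3–C14) | [Li]O[C@@H](CCl)CC1(SCCCS1)C[C@@H](O[Si](C)(C)C(C)(C)C)CC2(SCCCS2)C[C@@H](O[Si](C)(C)C(C)(C)C)CCO[Si](C)(C)C(C)(C)C | intermediate
13 | C3–C14 epoxide (oxirane C13–C14, dithianes at C7 and C11, OTBS at C3, C5, C9; stereocentres as in 55) | C1O[C@@H]1CC2(SCCCS2)C[C@@H](O[Si](C)(C)C(C)(C)C)CC3(SCCCS3)C[C@@H](O[Si](C)(C)C(C)(C)C)CCO[Si](C)(C)C(C)(C)C | intermediate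
14 | lithium alkoxide at C13 of the C3–C15 adduct (2-silyl dithiane at C15) | [Li]O[C@@H](CC1(SCCCS1)[Si](C)(C)C(C)(C)C)CC2(SCCCS2)C[C@@H](O[Si](C)(C)C(C)(C)C)CC3(SCCCS3)C[C@@H](O[Si](C)(C)C(C)(C)C)CCO[Si](C)(C)C(C)(C)C | intermediate
15 | lithium alkoxide of the C17 chlorohydrin (C3–C18) | [Li]O[C@H](CCl)CC1(SCCCS1)C[C@H](O[Si](C)(C)C(C)(C)C)CC2(SCCCS2)C[C@@H](O[Si](C)(C)C(C)(C)C)CC3(SCCCS3)C[C@@H](O[Si](C)(C)C(C)(C)C)CCO[Si](C)(C)C(C)(C)C | intermediate
16 | C3–C18 epoxide (oxirane C17–C18, dithianes at C7, C11, C15, OTBS at C3, C5, C9, C13; stereocentres as in 55) | C1O[C@H]1CC2(SCCCS2)C[C@H](O[Si](C)(C)C(C)(C)C)CC3(SCCCS3)C[C@@H](O[Si](C)(C)C(C)(C)C)CC4(SCCCS4)C[C@@H](O[Si](C)(C)C(C)(C)C)CCO[Si](C)(C)C(C)(C)C | intermediate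
17 | lithium alkoxide at C17 of the C3–C19 adduct (2-silyl dithiane at C19) | [Li]O[C@H](CC1(SCCCS1)[Si](C)(C)C(C)(C)C)CC2(SCCCS2)C[C@H](O[Si](C)(C)C(C)(C)C)CC3(SCCCS3)C[C@@H](O[Si](C)(C)C(C)(C)C)CC4(SCCCS4)C[C@@H](O[Si](C)(C)C(C)(C)C)CCO[Si](C)(C)C(C)(C)C | intermediate
18 | lithium alkoxide of the C21 chlorohydrin (C3–C22) | [Li]O[C@@H](CCl)CC1(SCCCS1)C[C@@H](O[Si](C)(C)C(C)(C)C)CC2(SCCCS2)C[C@H](O[Si](C)(C)C(C)(C)C)CC3(SCCCS3)C[C@@H](O[Si](C)(C)C(C)(C)C)CC4(SCCCS4)C[C@@H](O[Si](C)(C)C(C)(C)C)CCO[Si](C)(C)C(C)(C)C | intermediate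
19 | C3–C22 epoxide (oxirane C21–C22, dithianes at C7, C11, C15, C19, OTBS at C3, C5, C9, C13, C17; stereocentres as in 55) | C1O[C@@H]1CC2(SCCCS2)C[C@@H](O[Si](C)(C)C(C)(C)C)CC3(SCCCS3)C[C@H](O[Si](C)(C)C(C)(C)C)CC4(SCCCS4)C[C@@H](O[Si](C)(C)C(C)(C)C)CC5(SCCCS5)C[C@@H](O[Si](C)(C)C(C)(C)C)CCO[Si](C)(C)C(C)(C)C | intermediate
20 | ethylene oxide | C1CO1 | starting material
21 | lithium alkoxide at C21 of the C3–C23 adduct (2-silyl dithiane at C23) | [Li]O[C@@H](CC1(SCCCS1)[Si](C)(C)C(C)(C)C)CC2(SCCCS2)C[C@@H](O[Si](C)(C)C(C)(C)C)CC3(SCCCS3)C[C@H](O[Si](C)(C)C(C)(C)C)CC4(SCCCS4)C[C@@H](O[Si](C)(C)C(C)(C)C)CC5(SCCCS5)C[C@@H](O[Si](C)(C)C(C)(C)C)CCO[Si](C)(C)C(C)(C)C | intermediate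
22 | C3–C25 primary alcohol with dithianes at C7, C11, C15, C19, C23 and OTBS at C3, C5, C9, C13, C17, C21 | OCCC1(SCCCS1)C[C@H](O[Si](C)(C)C(C)(C)C)CC2(SCCCS2)C[C@@H](O[Si](C)(C)C(C)(C)C)CC3(SCCCS3)C[C@H](O[Si](C)(C)C(C)(C)C)CC4(SCCCS4)C[C@@H](O[Si](C)(C)C(C)(C)C)CC5(SCCCS5)C[C@@H](O[Si](C)(C)C(C)(C)C)CCO[Si](C)(C)C(C)(C)C | intermediate
23 | C3–C25 primary alcohol (C25 OH; OTBS at C3, C5, C9, C13, C17, C21) | OCCCC[C@H](O[Si](C)(C)C(C)(C)C)CCC[C@@H](O[Si](C)(C)C(C)(C)C)CCC[C@H](O[Si](C)(C)C(C)(C)C)CCC[C@@H](O[Si](C)(C)C(C)(C)C)CCC[C@@H](O[Si](C)(C)C(C)(C)C)CCO[Si](C)(C)C(C)(C)C | intermediate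
24 | C3–C25 aldehyde, left fragment (C25 CHO) | O=CCCC[C@H](O[Si](C)(C)C(C)(C)C)CCC[C@@H](O[Si](C)(C)C(C)(C)C)CCC[C@H](O[Si](C)(C)C(C)(C)C)CCC[C@@H](O[Si](C)(C)C(C)(C)C)CCC[C@@H](O[Si](C)(C)C(C)(C)C)CCO[Si](C)(C)C(C)(C)C | intermediate
25 | (E)-hept-2-en-1-ol | CCCC/C=C/CO | starting material
26 | (2R,3R)-2,3-epoxyheptan-1-ol | CCCC[C@H]1O[C@@H]1CO | intermediate
27 | (2S,3S)-3-methylheptane-1,2-diol | CCCC[C@H](C)[C@H](O)CO | intermediate
28 | (2S,3S)-2-hydroxy-3-methylheptyl 4-methylbenzenesulfonate | CCCC[C@H](C)[C@H](O)COS(=O)(=O)c1ccc(C)cc1 | intermediate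
29 | (2S)-2-[(2S)-hexan-2-yl]oxirane (C34–C40, epoxide C34–C35) | CCCC[C@H](C)[C@H]1CO1 | intermediate
30 | 2-(2-bromoethyl)-1,3-dioxane | BrCCC1OCCCO1 | starting material
31 | [2-(1,3-dioxan-2-yl)ethyl]magnesium bromide | Br[Mg]CCC1OCCCO1 | intermediate
32 | (S)-1-chloro-5-(1,3-dioxan-2-yl)pentan-2-ol | ClC[C@@H](O)CCCC1OCCCO1 | intermediate
33 | (S)-2-[3-(1,3-dioxan-2-yl)propyl]oxirane | C1O[C@H]1CCCC2OCCCO2 | intermediate
34 | (S)-7-(1,3-dioxan-2-yl)hept-1-en-4-ol | C=CC[C@@H](O)CCCC1OCCCO1 | intermediate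
35 | (S)-7-(1,3-dithian-2-yl)hept-1-en-4-ol | C=CC[C@@H](O)CCCC1SCCCS1 | intermediate
36 | (S)-2-{4-[(4-methoxybenzyl)oxy]hept-6-en-1-yl}-1,3-dithiane (C26–C33) | C=CC[C@@H](OCc1ccc(OC)cc1)CCCC2SCCCS2 | intermediate
37 | 2-lithio derivative of 36 | [Li]C1(SCCCS1)CCC[C@H](OCc2ccc(OC)cc2)CC=C | intermediate
38 | C26–C40 hydroxy dithiane (C35 OH, C33 dithiane, C29 OPMB, C26=C27 alkene) | CCCC[C@H](C)[C@H](O)CC1(SCCCS1)CCC[C@H](OCc2ccc(OC)cc2)CC=C | intermediate
39 | C26–C40 β-hydroxy ketone (C35 OH, C33 C=O) | CCCC[C@H](C)[C@H](O)CC(=O)CCC[C@H](OCc1ccc(OC)cc1)CC=C | intermediate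
40 | C26–C40 anti-diol monoacetate (C35 OAc, C33 OH) | CCCC[C@H](C)[C@H](OC(C)=O)C[C@@H](O)CCC[C@H](OCc1ccc(OC)cc1)CC=C | intermediate
41 | C26–C40 alkene (C35 OAc, C33 OTBS, C29 OPMB) | CCCC[C@H](C)[C@H](OC(C)=O)C[C@@H](O[Si](C)(C)C(C)(C)C)CCC[C@H](OCc1ccc(OC)cc1)CC=C | intermediate
42 | C26–C40 methyl ketone, right fragment (C27 C=O) | CCCC[C@H](C)[C@H](OC(C)=O)C[C@@H](O[Si](C)(C)C(C)(C)C)CCC[C@H](OCc1ccc(OC)cc1)CC(C)=O | intermediate
43 | dicyclohexylboron enolate of 42 (C26=C27) | CCCC[C@H](C)[C@H](OC(C)=O)C[C@@H](O[Si](C)(C)C(C)(C)C)CCC[C@H](OCc1ccc(OC)cc1)CC(=C)OB(C2CCCCC2)C3CCCCC3 | intermediate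
44 | boron aldolate (C27 ketone, C25 O-B(c-C6H11)2), full C3–C40 chain | CCCC[C@H](C)[C@H](OC(C)=O)C[C@@H](O[Si](C)(C)C(C)(C)C)CCC[C@H](OCc1ccc(OC)cc1)CC(=O)C[C@@H](OB(C2CCCCC2)C3CCCCC3)CCC[C@H](O[Si](C)(C)C(C)(C)C)CCC[C@@H](O[Si](C)(C)C(C)(C)C)CCC[C@H](O[Si](C)(C)C(C)(C)C)CCC[C@@H](O[Si](C)(C)C(C)(C)C)CCC[C@@H](O[Si](C)(C)C(C)(C)C)CCO[Si](C)(C)C(C)(C)C | intermediate
45 | C3–C40 chain with syn-C25,C27-diol (C35 OAc, C29 OPMB, OTBS at C3, C5, C9, C13, C17, C21, C33) | CCCC[C@H](C)[C@H](OC(C)=O)C[C@@H](O[Si](C)(C)C(C)(C)C)CCC[C@H](OCc1ccc(OC)cc1)C[C@@H](O)C[C@@H](O)CCC[C@H](O[Si](C)(C)C(C)(C)C)CCC[C@@H](O[Si](C)(C)C(C)(C)C)CCC[C@H](O[Si](C)(C)C(C)(C)C)CCC[C@@H](O[Si](C)(C)C(C)(C)C)CCC[C@@H](O[Si](C)(C)C(C)(C)C)CCO[Si](C)(C)C(C)(C)C | intermediate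
46 | C25,C27-acetonide of 45 | CCCC[C@H](C)[C@H](OC(C)=O)C[C@@H](O[Si](C)(C)C(C)(C)C)CCC[C@H](OCc1ccc(OC)cc1)C[C@@H]2C[C@@H](OC(C)(C)O2)CCC[C@H](O[Si](C)(C)C(C)(C)C)CCC[C@@H](O[Si](C)(C)C(C)(C)C)CCC[C@H](O[Si](C)(C)C(C)(C)C)CCC[C@@H](O[Si](C)(C)C(C)(C)C)CCC[C@@H](O[Si](C)(C)C(C)(C)C)CCO[Si](C)(C)C(C)(C)C | intermediate
47 | lithium enolate of the C35 acetate of 46 | CCCC[C@H](C)[C@H](OC(=C)O[Li])C[C@@H](O[Si](C)(C)C(C)(C)C)CCC[C@H](OCc1ccc(OC)cc1)C[C@@H]2C[C@@H](OC(C)(C)O2)CCC[C@H](O[Si](C)(C)C(C)(C)C)CCC[C@@H](O[Si](C)(C)C(C)(C)C)CCC[C@H](O[Si](C)(C)C(C)(C)C)CCC[C@@H](O[Si](C)(C)C(C)(C)C)CCC[C@@H](O[Si](C)(C)C(C)(C)C)CCO[Si](C)(C)C(C)(C)C | intermediate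
48 | C35 (diethoxyphosphanyl)acetate (phosphonite ester) | CCCC[C@H](C)[C@H](OC(=O)CP(OCC)OCC)C[C@@H](O[Si](C)(C)C(C)(C)C)CCC[C@H](OCc1ccc(OC)cc1)C[C@@H]2C[C@@H](OC(C)(C)O2)CCC[C@H](O[Si](C)(C)C(C)(C)C)CCC[C@@H](O[Si](C)(C)C(C)(C)C)CCC[C@H](O[Si](C)(C)C(C)(C)C)CCC[C@@H](O[Si](C)(C)C(C)(C)C)CCC[C@@H](O[Si](C)(C)C(C)(C)C)CCO[Si](C)(C)C(C)(C)C | intermediate
49 | C35 diethylphosphonoacetate (C3 OTBS) | CCCC[C@H](C)[C@H](OC(=O)CP(=O)(OCC)OCC)C[C@@H](O[Si](C)(C)C(C)(C)C)CCC[C@H](OCc1ccc(OC)cc1)C[C@@H]2C[C@@H](OC(C)(C)O2)CCC[C@H](O[Si](C)(C)C(C)(C)C)CCC[C@@H](O[Si](C)(C)C(C)(C)C)CCC[C@H](O[Si](C)(C)C(C)(C)C)CCC[C@@H](O[Si](C)(C)C(C)(C)C)CCC[C@@H](O[Si](C)(C)C(C)(C)C)CCO[Si](C)(C)C(C)(C)C | intermediate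
50 | C35 diethylphosphonoacetate with free C3 primary alcohol | CCCC[C@H](C)[C@H](OC(=O)CP(=O)(OCC)OCC)C[C@@H](O[Si](C)(C)C(C)(C)C)CCC[C@H](OCc1ccc(OC)cc1)C[C@@H]2C[C@@H](OC(C)(C)O2)CCC[C@H](O[Si](C)(C)C(C)(C)C)CCC[C@@H](O[Si](C)(C)C(C)(C)C)CCC[C@H](O[Si](C)(C)C(C)(C)C)CCC[C@@H](O[Si](C)(C)C(C)(C)C)CCC[C@@H](O[Si](C)(C)C(C)(C)C)CCO | intermediate
51 | seco precursor: C35 diethylphosphonoacetate with C3 aldehyde | CCCC[C@H](C)[C@H](OC(=O)CP(=O)(OCC)OCC)C[C@@H](O[Si](C)(C)C(C)(C)C)CCC[C@H](OCc1ccc(OC)cc1)C[C@@H]2C[C@@H](OC(C)(C)O2)CCC[C@H](O[Si](C)(C)C(C)(C)C)CCC[C@@H](O[Si](C)(C)C(C)(C)C)CCC[C@H](O[Si](C)(C)C(C)(C)C)CCC[C@@H](O[Si](C)(C)C(C)(C)C)CCC[C@@H](O[Si](C)(C)C(C)(C)C)CC=O | intermediate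
52 | 36-membered (E)-2-enoate macrolactone (OTBS at C5, C9, C13, C17, C21, C33; C25,C27-acetonide; C29 OPMB) | CCCC[C@H](C)[C@H]1C[C@@H](O[Si](C)(C)C(C)(C)C)CCC[C@H](OCc2ccc(OC)cc2)C[C@@H]3C[C@@H](OC(C)(C)O3)CCC[C@H](O[Si](C)(C)C(C)(C)C)CCC[C@@H](O[Si](C)(C)C(C)(C)C)CCC[C@H](O[Si](C)(C)C(C)(C)C)CCC[C@@H](O[Si](C)(C)C(C)(C)C)CCC[C@@H](O[Si](C)(C)C(C)(C)C)C/C=C/C(=O)O1 | intermediate
53 | protected (3R)-3-methyl macrolactone | CCCC[C@H](C)[C@H]1C[C@@H](O[Si](C)(C)C(C)(C)C)CCC[C@H](OCc2ccc(OC)cc2)C[C@@H]3C[C@@H](OC(C)(C)O3)CCC[C@H](O[Si](C)(C)C(C)(C)C)CCC[C@@H](O[Si](C)(C)C(C)(C)C)CCC[C@H](O[Si](C)(C)C(C)(C)C)CCC[C@@H](O[Si](C)(C)C(C)(C)C)CCC[C@@H](O[Si](C)(C)C(C)(C)C)C[C@@H](C)CC(=O)O1 | intermediate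
54 | C29 alcohol (PMB removed) | CCCC[C@H](C)[C@H]1C[C@@H](O[Si](C)(C)C(C)(C)C)CCC[C@H](O)C[C@@H]2C[C@@H](OC(C)(C)O2)CCC[C@H](O[Si](C)(C)C(C)(C)C)CCC[C@@H](O[Si](C)(C)C(C)(C)C)CCC[C@H](O[Si](C)(C)C(C)(C)C)CCC[C@@H](O[Si](C)(C)C(C)(C)C)CCC[C@@H](O[Si](C)(C)C(C)(C)C)C[C@@H](C)CC(=O)O1 | intermediate
55 | target macrolide CNP0225459.2 | CCCC[C@H](C)[C@H]1C[C@@H](O)CCC[C@H](O)C[C@@H](O)C[C@@H](O)CCC[C@H](O)CCC[C@@H](O)CCC[C@H](O)CCC[C@@H](O)CCC[C@@H](O)C[C@@H](C)CC(=O)O1 | target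

**Total step count:** 31 steps.
**Longest linear sequence:** 18 steps (steps 1, 2 and 4–10, then 23–31; equally steps 14–22, then 23–31).

**Steps most likely to fail**

1. Step 29. The chiral copper catalyst may discriminate poorly between the faces of the flexible macrocyclic enoate, or 1,2-addition to the lactone may compete. The fallback sets out from 52 and returns at 53, and moves stereocontrol from methyl delivery to hydride delivery. Unselective Me2CuLi addition to 52 with trapping of the enolate by PhSeBr should give the α-phenylselanyl β-methyl lactone F1. Oxidation with H2O2/pyridine and selenoxide syn-elimination should give the (E)-3-methyl-2-enoate macrolactone F2, to be freed of any (Z) isomer. Copper hydride asymmetric conjugate reduction (Cu(OAc)2·H2O, the DTBM-SEGPHOS antipode that delivers hydride to the Si face of C3, PMHS, t-BuOH, toluene) should then give 53.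

2. Step 25. The acetate enolate may be phosphinylated incompletely, or undergo Claisen-type self-condensation, on this large substrate. The fallback sets out from 46 and returns at 49, and replaces C–P bond formation by acyl exchange. Methanolysis (K2CO3, MeOH, rt) should give the C35 alcohol F3, which is esterified with diethylphosphonoacetic acid (EDC·HCl, DMAP, CH2Cl2) to give 49.

3. Step 4 (the same applies to steps 5 to 8). The silyl migration may be incomplete, the relayed carbanion may attack the chloromethyl carbon of epichlorohydrin and so erode C9, or the new epoxide may be alkylated twice. The fallback sets out from 3 and returns at 9, and separates the relay into discrete alkylations. 2-Lithio-1,3-dithiane (from 1,3-dithiane and n-BuLi, THF, −25 °C) opens 3 to give the C5 hydroxy dithiane F4. TBSCl and imidazole in DMF give the bis-silyl ether F5. A second lithiation (t-BuLi, THF/HMPA, −78 °C) and reaction with (S)-epichlorohydrin 6, followed by warming, close the C9–C10 epoxide 9.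

**Further compounds**

F1 | step 29 | α-phenylselanyl β-methyl macrolactone (C2/C3 diastereomer mixture) | CCCC[C@H](C)[C@H]1C[C@@H](O[Si](C)(C)C(C)(C)C)CCC[C@H](OCc2ccc(OC)cc2)C[C@@H]3C[C@@H](OC(C)(C)O3)CCC[C@H](O[Si](C)(C)C(C)(C)C)CCC[C@@H](O[Si](C)(C)C(C)(C)C)CCC[C@H](O[Si](C)(C)C(C)(C)C)CCC[C@@H](O[Si](C)(C)C(C)(C)C)CCC[C@@H](O[Si](C)(C)C(C)(C)C)CC(C)C([Se]c4ccccc4)C(=O)O1
F2 | step 29 | (E)-3-methyl-2-enoate macrolactone | CCCC[C@H](C)[C@H]1C[C@@H](O[Si](C)(C)C(C)(C)C)CCC[C@H](OCc2ccc(OC)cc2)C[C@@H]3C[C@@H](OC(C)(C)O3)CCC[C@H](O[Si](C)(C)C(C)(C)C)CCC[C@@H](O[Si](C)(C)C(C)(C)C)CCC[C@H](O[Si](C)(C)C(C)(C)C)CCC[C@@H](O[Si](C)(C)C(C)(C)C)CCC[C@@H](O[Si](C)(C)C(C)(C)C)C/C(C)=C/C(=O)O1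
F3 | step 25 | C35 alcohol (acetate removed from 46) | CCCC[C@H](C)[C@H](O)C[C@@H](O[Si](C)(C)C(C)(C)C)CCC[C@H](OCc1ccc(OC)cc1)C[C@@H]2C[C@@H](OC(C)(C)O2)CCC[C@H](O[Si](C)(C)C(C)(C)C)CCC[C@@H](O[Si](C)(C)C(C)(C)C)CCC[C@H](O[Si](C)(C)C(C)(C)C)CCC[C@@H](O[Si](C)(C)C(C)(C)C)CCC[C@@H](O[Si](C)(C)C(C)(C)C)CCO[Si](C)(C)C(C)(C)C
F4 | step 4 | C5 hydroxy dithiane (C3–C7, C3 OTBS) | C1CSC(SC1)C[C@@H](O)CCO[Si](C)(C)C(C)(C)C
F5 | step 4 | C3,C5-bis-silyl ether dithiane (C3–C7) | C1CSC(SC1)C[C@@H](O[Si](C)(C)C(C)(C)C)CCO[Si](C)(C)C(C)(C)C
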